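Ring B is a cyclohept-4-enone (ketone C6, alkene C9=C10) fused to lactone D, the retron of a rhodium-catalysed vinylcyclopropane–alkyne (5+2) cycloaddition. A 1-siloxy-1-alkenylcyclopropane (C6, C7, C8, with the ring A alkene C5=C11) and a propiolate ester on the C13 oxygen (C12, C9, C10) react in one operation: C8–C9 closes lactone D, C10–C11 (vinylic CH to the ring A/B fusion CH) closes ring B, C11 is set, and the silyl enol ether left at C5=C6 is the masked ketone. The precursor is a bicyclo[3.1.0]hexane carrying an exo cyclohexadienyl group, assembled from a gem-dibromocyclopropane and an enantiopure dienyl triflate.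

Key step: step 16

Locants used below: C1 CH bearing isopropenyl; C2 ring A CH2; C3 enol carbon; C4 ester-bearing carbon; C5 ring A/B fusion CH next to the ketone; C6 ketone; C7 ring B/C fusion CH; C8 CH shared by rings B, C and D; C9 lactone α-carbon; C10 vinylic CH; C11 ring A/B fusion CH; C12 lactone carbonyl; C13 CH–O; C14 ring C CH2; C15 C(CH3)OH. Rings: A (C1–C5, C11), B (C5–C11), C (C7, C8, C13–C15), D (lactone).

Remark: C5 lies between the C6 ketone and the ring A enol, so its cis-fused configuration is taken to be the thermodynamic one and is left to equilibration in the last step.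

Step 1
Reactants: 1 5,6-dihydro-2H-pyran-2-one; 2 isopropenylboronic acid pinacol ester
Product: 3 (R)-4-(prop-1-en-2-yl)tetrahydro-2H-pyran-2-one
Conditions: [Rh(OH)(cod)]2 (cat.), (R)-BINAP, dioxane/H2O 10:1, 60 °C
Reagents that add atoms: none
Why: Hayashi–Miyaura rhodium-catalysed asymmetric 1,4-addition of the alkenylboron reagent to the unsaturated lactone; the BINAP-bound rhodium alkenyl should add to one enantiotopic face and set the isopropenyl-bearing centre (later C1) as R.

Step 2
Reactants: 3 (R)-4-(prop-1-en-2-yl)tetrahydro-2H-pyran-2-one; 4 methyl acetate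
Product: 5 methyl (R)-7-hydroxy-3-oxo-5-(prop-1-en-2-yl)heptanoate
Conditions: LiN(i-Pr)2, THF, −78 to −40 °C
Reagents that add atoms: none
Why: Claisen-type acylation of the lithium enolate of methyl acetate by the lactone carbonyl; the ring-opened product rests as its β-keto ester enolate, so a second addition should not occur and the stereocentre is untouched.

Step 3
Reactants: 5 methyl (R)-7-hydroxy-3-oxo-5-(prop-1-en-2-yl)heptanoate
Product: 7 methyl (R)-6-oxo-4-(prop-1-en-2-yl)cyclohex-1-ene-1-carboxylate, via keto aldehyde 6 (not isolated)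
Conditions: Dess–Martin periodinane, NaHCO3, CH2Cl2, 0 °C; then piperidine, AcOH, 23 °C
Reagents that add atoms: none
Why: Dess–Martin oxidation of the primary alcohol followed by intramolecular Knoevenagel condensation of the β-keto ester with the aldehyde should close ring A as the alkylidene β-keto ester; the existing centre is untouched.

Step 4
Reactants: 7 methyl (R)-6-oxo-4-(prop-1-en-2-yl)cyclohex-1-ene-1-carboxylate
Product: 9 methyl (R)-2-methoxy-6-oxo-4-(prop-1-en-2-yl)cyclohex-1-ene-1-carboxylate, via selenide 8 (not isolated)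
Conditions: NaOMe, MeOH/THF, −20 °C; PhSeCl, −78 °C; then H2O2, pyridine, CH2Cl2, 0 °C
Reagents that add atoms: sodium methoxide [Na+].[O-]C
Why: Oxa-Michael addition of methoxide, α-selenenylation of the resulting β-keto ester enolate trans to the new methoxy group and selenoxide syn-elimination toward the only β-hydrogen should give the vinylogous ester; the ketone (C5) and the enol ether (C3) never become equivalent, so the R centre cannot be lost through a symmetrical triketone.

Step 5
Reactants: 9 methyl (R)-2-methoxy-6-oxo-4-(prop-1-en-2-yl)cyclohex-1-ene-1-carboxylate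
Product: 10 methyl (R)-2-methoxy-4-(prop-1-en-2-yl)-6-(trifluoromethanesulfonyloxy)cyclohexa-1,5-diene-1-carboxylate
Conditions: LiN(i-Pr)2, THF, −78 °C; PhNTf2, −78 to 0 °C
Reagents that add atoms: N-phenyl-bis(trifluoromethanesulfonimide) O=S(=O)(N(c1ccccc1)S(=O)(=O)C(F)(F)F)C(F)(F)F
Why: Kinetic α'-deprotonation of the vinylogous ester at C11 and O-sulfonylation of the cross-conjugated enolate should give the dienyl triflate with the C5=C11 alkene in place.

Step 6
Reactants: 11 (R)-4-(tert-butyldimethylsilyloxy)cyclopent-2-en-1-one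
Product: 12 (1S,4R)-4-(tert-butyldimethylsilyloxy)-1-methylcyclopent-2-en-1-ol
Conditions: MeLi, CeCl3, THF, −78 °C
Reagents that add atoms: methyllithium [Li]C
Why: 1,2-Addition of the organometallic reagent to the enone carbonyl anti to the silyloxy group should set the tertiary carbinol (later C15) with its hydroxyl cis to the silyl ether.

Step 7
Reactants: 12 (1S,4R)-4-(tert-butyldimethylsilyloxy)-1-methylcyclopent-2-en-1-ol
Product: 13 (1S,4R)-1-methylcyclopent-2-ene-1,4-diol
Conditions: Bu4NF, THF, 0 °C
Reagents that add atoms: none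
Why: Fluoride-mediated desilylation frees the secondary alcohol so that both hydroxyls can direct the next step; no stereocentre is affected.

Step 8
Reactants: 13 (1S,4R)-1-methylcyclopent-2-ene-1,4-diol
Product: 14 (1R,2S,4R,5S)-6,6-dibromo-2-methylbicyclo[3.1.0]hexane-2,4-diol
Conditions: CHBr3, 50 % aq. NaOH, BnEt3NCl (cat.), CH2Cl2, 0 to 23 °C
Reagents that add atoms: bromoform BrC(Br)Br
Why: Phase-transfer dibromocarbene cyclopropanation; both allylic hydroxyls direct the carbene and the methyl group shields the opposite face, so the cyclopropane (C7, C8) should form cis to both hydroxyls.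

Step 9
Reactants: 14 (1R,2S,4R,5S)-6,6-dibromo-2-methylbicyclo[3.1.0]hexane-2,4-diol
Product: 15 (1R,2S,4R,5S)-6,6-dibromo-2-methyl-2,4-bis(triethylsilyloxy)bicyclo[3.1.0]hexane
Conditions: TESOTf, 2,6-lutidine, CH2Cl2, −78 to 0 °C
Reagents that add atoms: triethylsilyl trifluoromethanesulfonate CC[Si](CC)(CC)OS(=O)(=O)C(F)(F)F
Why: Silylation of both hydroxyls under non-ionising basic conditions protects them for the organolithium step; no stereocentre is affected.

Step 10
Reactants: 15 (1R,2S,4R,5S)-6,6-dibromo-2-methyl-2,4-bis(triethylsilyloxy)bicyclo[3.1.0]hexane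
Product: 17 2-methyl-6,6-bis(pinacolboryl)-2,4-bis(triethylsilyloxy)bicyclo[3.1.0]hexane (ring stereocentres as in 15), via lithium carbenoid 16 (not isolated)
Conditions: n-BuLi, THF/Et2O, −110 °C; B2pin2, −110 to 23 °C
Reagents that add atoms: bis(pinacolato)diboron CC1(C)OB(OC1(C)C)B1OC(C)(C)C(C)(C)O1
Why: Bromine–lithium exchange gives the cyclopropylidene carbenoid, which is borylated and undergoes a Matteson-type 1,2-boryl shift with loss of bromide; the geminal bis(boronate) results whichever bromine is exchanged, so no stereochemical issue arises here.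

Step 11
Reactants: 17 2-methyl-6,6-bis(pinacolboryl)-2,4-bis(triethylsilyloxy)bicyclo[3.1.0]hexane; 10 methyl (R)-2-methoxy-4-(prop-1-en-2-yl)-6-(trifluoromethanesulfonyloxy)cyclohexa-1,5-diene-1-carboxylate
Product: 18 coupled boronate: C5 of the ring A diene bonded exo to C6 of the bicyclo[3.1.0]hexane, pinacolboryl endo on C6 (other stereocentres as in 10 and 15)
Conditions: Pd(OAc)2 (cat.), SPhos, K3PO4, THF/H2O, 40 °C
Reagents that add atoms: none
Why: Suzuki–Miyaura mono-coupling of a geminal bis(boronate) with an alkenyl triflate; only the exo boron on the convex face, remote from the two silyloxy groups, should transmetalate (with retention), which fixes C6 with the dienyl group exo and the remaining boron endo.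

Step 12
Reactants: 18 coupled boronate
Product: 19 endo cyclopropanol (C6–OH endo, dienyl exo)
Conditions: H2O2, NaOH (aq.), THF, 0 °C
Reagents that add atoms: hydrogen peroxide OO
Why: Oxidation of the carbon–boron bond proceeds with retention, so the endo boronate should become the endo cyclopropanol.

Step 13
Reactants: 19 endo cyclopropanol
Product: 20 cyclopropyl tert-butyldimethylsilyl ether of 19
Conditions: TBSOTf, 2,6-lutidine, CH2Cl2, −78 °C
Reagents that add atoms: tert-butyldimethylsilyl trifluoromethanesulfonate CC(C)(C)[Si](C)(C)OS(=O)(=O)C(F)(F)F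
Why: Silylation of the tertiary cyclopropanol gives the 1-siloxy-1-alkenylcyclopropane needed for the cycloaddition and protects it against ring opening.

Step 14
Reactants: 20 cyclopropyl tert-butyldimethylsilyl ether
Product: 21 secondary alcohol (C13–OH free, tertiary C15–OTES and cyclopropyl OTBS kept)
Conditions: HF·pyridine, pyridine, THF, 0 °C
Reagents that add atoms: none
Why: Selective desilylation; the secondary triethylsilyl ether should be cleaved much faster than the tertiary triethylsilyl ether and the hindered tertiary tert-butyldimethylsilyl ether.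

Step 15
Reactants: 21 secondary alcohol; 22 propiolic acid
Product: 23 propiolate ester of 21 on the C13 oxygen
Conditions: DCC, DMAP (cat.), CH2Cl2, −20 to 0 °C
Reagents that add atoms: none
Why: Steglich esterification of the only free hydroxyl installs the alkyne on the C13 oxygen with retention, cis to the cyclopropane.

Step 16
Reactants: 23 propiolate ester
Product: 24 tetracyclic cycloadduct (rings A–D complete; C6 as tert-butyldimethylsilyl enol ether C5=C6, C3 as methyl enol ether, C15 as triethylsilyl ether)
Conditions: [Rh(CO)2Cl]2 (5 mol %), toluene (0.01 M), 80 °C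
Reagents that add atoms: none
Why: Monovalent rhodium should coordinate the exo alkene C5=C11 and insert into the adjacent C6–C8 cyclopropane bond to give a σ-alkyl/π-allyl rhodacycle, the tethered alkyne then inserts into Rh–C8 and carbon–carbon reductive elimination joins C10 to the allyl terminus C11; this is the vinylcyclopropane–alkyne (5+2) cycloaddition known for 1-siloxy-1-vinylcyclopropanes and for π-components tethered to a cyclopropane carbon. Ring D closes as the five-membered lactone by the alkyne insertion (C8–C9, retention at C8) and ring B as the seven-membered cyclohepta-1,4-diene by the final reductive elimination (C10–C11). C11 is the only new stereocentre: the bond forms suprafacially on the alkene face turned toward the breaking C6–C8 bond, which for the exo alkenyl group places H11 cis to H7 and H8, and that same face is anti to the isopropenyl group on C1, so the two fragments are matched. The step needs cleavage of C6–C8 rather than C6–C7 (only C8 can be reached by the three-atom ester tether), (5+2) closure rather than (3+2) closure onto C6 (C6 is fully substituted and becomes the enol ether carbon), and reaction through the s-cis ester conformer (helped by heat and high dilution).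

Step 17
Reactants: 24 tetracyclic cycloadduct
Product: 25 target CNP0268969.1
Conditions: 1 M HCl (aq.), THF, 23 °C
Reagents that add atoms: water O
Why: Acid hydrolysis of the silyl enol ether (C6 ketone), the methyl enol ether (ring A β-keto ester, resting as its enol) and the triethylsilyl ether; C5 is protonated under equilibrating conditions and should settle in the cis ring fusion.

Compound list
1 | 5,6-dihydro-2H-pyran-2-one | O=C1C=CCCO1 | starting material
2 | isopropenylboronic acid pinacol ester | CC(=C)B1OC(C)(C)C(C)(C)O1 | starting material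
3 | (R)-4-(prop-1-en-2-yl)tetrahydro-2H-pyran-2-one | O=C1C[C@H](C(C)=C)CCO1 | intermediate
4 | methyl acetate | CC(=O)OC | starting material
5 | methyl (R)-7-hydroxy-3-oxo-5-(prop-1-en-2-yl)heptanoate | COC(=O)CC(=O)C[C@H](C(C)=C)CCO | intermediate
6 | methyl (R)-3,7-dioxo-5-(prop-1-en-2-yl)heptanoate (keto aldehyde, not isolated) | COC(=O)CC(=O)C[C@H](C(C)=C)CC=O | intermediate
7 | methyl (R)-6-oxo-4-(prop-1-en-2-yl)cyclohex-1-ene-1-carboxylate | O=C1C[C@H](C(C)=C)CC=C1C(=O)OC | intermediate
8 | methyl (4R)-2-methoxy-6-oxo-1-(phenylselanyl)-4-(prop-1-en-2-yl)cyclohexane-1-carboxylate (selenide, not isolated; C1 and C2 of the ring undefined) | COC(=O)C1([Se]c2ccccc2)C(OC)C[C@@H](C(C)=C)CC1=O | intermediate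
9 | methyl (R)-2-methoxy-6-oxo-4-(prop-1-en-2-yl)cyclohex-1-ene-1-carboxylate | O=C1C[C@H](C(C)=C)CC(OC)=C1C(=O)OC | intermediate
10 | methyl (R)-2-methoxy-4-(prop-1-en-2-yl)-6-(trifluoromethanesulfonyloxy)cyclohexa-1,5-diene-1-carboxylate | O=S(=O)(OC1=C[C@H](C(C)=C)CC(OC)=C1C(=O)OC)C(F)(F)F | intermediate
11 | (R)-4-(tert-butyldimethylsilyloxy)cyclopent-2-en-1-one | CC(C)(C)[Si](C)(C)O[C@H]1C=CC(=O)C1 | starting material
12 | (1S,4R)-4-(tert-butyldimethylsilyloxy)-1-methylcyclopent-2-en-1-ol | CC(C)(C)[Si](C)(C)O[C@H]1C=C[C@@](C)(O)C1 | intermediate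
13 | (1S,4R)-1-methylcyclopent-2-ene-1,4-diol | O[C@H]1C=C[C@@](C)(O)C1 | intermediate
14 | (1R,2S,4R,5S)-6,6-dibromo-2-methylbicyclo[3.1.0]hexane-2,4-diol (both hydroxyls cis to the cyclopropane) | O[C@@H]1C[C@](C)(O)[C@H]2[C@@H]1C2(Br)Br | intermediate
15 | (1R,2S,4R,5S)-6,6-dibromo-2-methyl-2,4-bis(triethylsilyloxy)bicyclo[3.1.0]hexane | CC[Si](CC)(CC)O[C@@H]1C[C@](C)(O[Si](CC)(CC)CC)[C@H]2[C@@H]1C2(Br)Br | intermediate
16 | 6-bromo-6-lithio carbenoid of 15 (not isolated; C6 configuration undefined) | CC[Si](CC)(CC)O[C@@H]1C[C@](C)(O[Si](CC)(CC)CC)[C@H]2[C@@H]1C2([Li])Br | intermediate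
17 | 2-methyl-6,6-bis(pinacolboryl)-2,4-bis(triethylsilyloxy)bicyclo[3.1.0]hexane (ring stereocentres as in 15) | CC[Si](CC)(CC)O[C@@H]1C[C@](C)(O[Si](CC)(CC)CC)[C@H]2[C@@H]1C2(B3OC(C)(C)C(C)(C)O3)B3OC(C)(C)C(C)(C)O3 | intermediate
18 | coupled boronate: ring A diene (C5) exo and pinacolboryl endo on C6 of the bicyclo[3.1.0]hexane | CC[Si](CC)(CC)O[C@@H]1C[C@](C)(O[Si](CC)(CC)CC)[C@H]2[C@@H]1[C@]2(B3OC(C)(C)C(C)(C)O3)C3=C[C@H](C(C)=C)CC(OC)=C3C(=O)OC | intermediate
19 | endo cyclopropanol (C6–OH endo, ring A diene exo) | CC[Si](CC)(CC)O[C@@H]1C[C@](C)(O[Si](CC)(CC)CC)[C@H]2[C@@H]1[C@]2(O)C3=C[C@H](C(C)=C)CC(OC)=C3C(=O)OC | intermediate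
20 | cyclopropyl tert-butyldimethylsilyl ether of 19 | CC[Si](CC)(CC)O[C@@H]1C[C@](C)(O[Si](CC)(CC)CC)[C@H]2[C@@H]1[C@]2(O[Si](C)(C)C(C)(C)C)C3=C[C@H](C(C)=C)CC(OC)=C3C(=O)OC | intermediate
21 | secondary alcohol (C13–OH free) | O[C@@H]1C[C@](C)(O[Si](CC)(CC)CC)[C@H]2[C@@H]1[C@]2(O[Si](C)(C)C(C)(C)C)C3=C[C@H](C(C)=C)CC(OC)=C3C(=O)OC | intermediate
22 | propiolic acid | C#CC(=O)O | starting material
23 | propiolate ester of 21 (cycloaddition precursor) | C#CC(=O)O[C@@H]1C[C@](C)(O[Si](CC)(CC)CC)[C@H]2[C@@H]1[C@]2(O[Si](C)(C)C(C)(C)C)C3=C[C@H](C(C)=C)CC(OC)=C3C(=O)OC | intermediate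
24 | tetracyclic cycloadduct (C5=C6 silyl enol ether, C3 methyl enol ether, C15 triethylsilyl ether) | C=C(C)[C@@H]1CC(OC)=C(C(=O)OC)C2=C(O[Si](C)(C)C(C)(C)C)[C@@H]3[C@@H]4C(=C[C@H]21)C(=O)O[C@@H]4C[C@]3(C)O[Si](CC)(CC)CC | intermediate
25 | target CNP0268969.1 | C=C(C)[C@@H]1CC(O)=C(C(=O)OC)[C@H]2C(=O)[C@@H]3[C@@H]4C(=C[C@H]21)C(=O)O[C@@H]4C[C@]3(C)O | target

Total step count: 17. Longest linear sequence: 12 steps (steps 6 to 17 from 11; the branch of steps 1 to 5 followed by steps 11 to 17 is equally long).

Steps most likely to fail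

Step 16. The ester tether may reach its reactive s-cis conformer too rarely, or the rhodacycle may close onto C6 (formal (3+2) path) or open the cyclopropane without cycloaddition. The fallback sets out from alcohol 21: an intermolecular rhodium-catalysed (5+2) cycloaddition with methyl propiolate ([Rh(CO)2Cl]2, 1,2-dichloroethane, 60 °C) should give the hydroxy ester cycloadduct F1, with the ester on C9 next to the cis hydroxyl on C13; lactonisation (pyridinium p-toluenesulfonate, toluene, 60 °C) then comes back to 24.

Step 11. Protodeboronation of the geminal bis(boronate) under the basic conditions, or failure of the fully substituted cyclopropyl boron to transmetalate, may outrun the coupling. The fallback sets out from 10 and 15: Miyaura borylation of 10 (B2pin2, PdCl2(dppf), KOAc, dioxane, 80 °C) gives the dienylboronate F2; kinetic exchange of the exposed exo bromine of 15 (t-BuLi, −110 °C) to carbenoid 16, addition of F2 and warming should trigger a Matteson-type 1,2-shift of the dienyl group with inversion at carbon and loss of bromide, which comes back to 18.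

Step 4. Phenylselanyl chloride may also add to the isopropenyl group, and the methanol adduct may revert before it is selenenylated. The fallback sets out from 7: conjugate addition of thiophenol (Et3N, CH2Cl2) gives the sulfide F3, chlorination with N-chlorosuccinimide and loss of HCl give the vinylogous thioester F4, and addition–elimination with NaOMe in methanol comes back to 9.

Further compounds
F1 | step 16 | hydroxy ester cycloadduct (methyl ester on C9, free C13 hydroxyl, otherwise as 24) | C=C(C)[C@@H]1CC(OC)=C(C(=O)OC)C2=C(O[Si](C)(C)C(C)(C)C)[C@@H]3[C@H](C(C(=O)OC)=C[C@H]21)[C@H](O)C[C@]3(C)O[Si](CC)(CC)CC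
F2 | step 11 | methyl (R)-2-methoxy-4-(prop-1-en-2-yl)-6-(4,4,5,5-tetramethyl-1,3,2-dioxaborolan-2-yl)cyclohexa-1,5-diene-1-carboxylate | CC1(C)OB(OC1(C)C)C2=C[C@H](C(C)=C)CC(OC)=C2C(=O)OC
F3 | step 4 | methyl 6-oxo-2-(phenylsulfanyl)-4-(prop-1-en-2-yl)cyclohexane-1-carboxylate (isopropenyl-bearing centre as in 7) | COC(=O)C1C(Sc2ccccc2)C[C@@H](C(C)=C)CC1=O
F4 | step 4 | methyl 6-oxo-2-(phenylsulfanyl)-4-(prop-1-en-2-yl)cyclohex-1-ene-1-carboxylate (isopropenyl-bearing centre as in 7) | O=C1C[C@H](C(C)=C)CC(Sc2ccccc2)=C1C(=O)OC
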